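## Retrosynthetic overview

1. The 14-membered carbocycle is closed last, at the Z-C9=C10 alkene, by ring-closing metathesis of the bis-terminal diene 21.
2. The tetrahydropyran comes from the key C13–O bond: 6-exo opening of a (12S,13S)-epoxide by O3. O3 is installed earlier by organocatalytic α-aminoxylation and is unmasked in the same flask as the epoxidation.
3. The γ-lactone and the C1–C2 bond come from an indium Barbier 2-(methoxycarbonyl)allylation of the α-aminoxy aldehyde with allylic bromide 15.
4. Aldehyde 5 comes from (R)-linalool (C8 from the chiral pool, C4 by transfer hydrogenation). Bromide 15 comes from pent-1-en-4-yne, oxirane and methyl propiolate.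
5. Ring order: γ-lactone, then tetrahydropyran, then macrocycle.

Assumption: locants C1–C20 in the Why lines follow cembrane numbering (lactone on C1/C2, ether bridge C3–O–C13, carbinols C8 and C12, alkene C9=C10), and the target is (1R,2S,3R,4S,8R,9Z,12S,13R) as read from the given SMILES.

## Route

Step 1
Reactants: 1 (R)-(−)-linalool
Product: 2 (2E,6R)-6-hydroxy-2,6-dimethylocta-2,7-dienal
Conditions: SeO2 (1.1 equiv), 1,4-dioxane, 80 °C
Reagents that add atoms: selenium dioxide O=[Se]=O
Why: Riley allylic oxidation (ene/[2,3] sequence) attacks only the (E)-methyl of the trisubstituted alkene and runs on to the enal, while the vinyl carbinol has no allylic C–H and C8 (R, from the pool) is untouched.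

Step 2
Reactants: 2 (2E,6R)-6-hydroxy-2,6-dimethylocta-2,7-dienal
Product: 4 (2E,7R)-7-hydroxy-3,7-dimethylnona-2,8-dienal, via dienol methyl ether 3 (not isolated)
Conditions: Ph3P(CH2OMe)Cl, KOtBu (excess), THF, 0 °C; then aq. oxalic acid, THF, rt
Reagents that add atoms: (methoxymethyl)triphenylphosphonium chloride COC[P+](c1ccccc1)(c1ccccc1)c1ccccc1.[Cl-]; water O
Why: Wittig methoxymethylenation gives the 1-methoxydiene, and mild acid hydrolysis with vinylogous protonation at the diene terminus gives the one-carbon-homologated conjugated enal; no stereocentre is formed and the E/Z mixture obtained is acceptable for step 3.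

Step 3
Reactants: 4 (2E,7R)-7-hydroxy-3,7-dimethylnona-2,8-dienal
Product: 5 (3S,7R)-7-hydroxy-3,7-dimethylnon-8-enal
Conditions: Hantzsch ester (1.1 equiv), morpholinium (S)-TRIP (10 mol%, the enantiomer of the salt that gives (R)-citronellal from citral), dioxane, 50 °C
Reagents that add atoms: none
Why: Counteranion-directed organocatalytic transfer hydrogenation (citral-to-citronellal type) delivers hydride to one face of the E/Z-equilibrating iminium ion and sets C4 (S), and the isolated vinyl group is inert.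

Step 4
Reactants: 6 pent-1-en-4-yne; 7 oxirane
Product: 10 (3E)-4-methylhepta-3,6-dien-1-ol, via alkenylalane 8 (not isolated), via lithium alanate 9 (not isolated)
Conditions: Me3Al, Cp2ZrCl2 (cat.), (CH2Cl)2, rt; then n-BuLi, THF, −30 °C; then oxirane, −30 °C to rt
Reagents that add atoms: trimethylaluminium C[Al](C)C
Why: Negishi Zr-catalysed syn-methylalumination of the terminal alkyne (alkyne reacts before alkene) fixes the E-trisubstituted C12=C13 alkene, and the alanate opens oxirane with retention of alkene geometry.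

Step 5
Reactants: 10 (3E)-4-methylhepta-3,6-dien-1-ol
Product: 11 (3E)-4-methylhepta-3,6-dienal
Conditions: Dess–Martin periodinane, pyridine, CH2Cl2, 0 °C; used crude
Reagents that add atoms: none
Why: Dess–Martin oxidation under buffered, non-basic conditions gives the β,γ-unsaturated aldehyde without moving the alkene into conjugation.

Step 6
Reactants: 11 (3E)-4-methylhepta-3,6-dienal; 12 methyl propiolate
Product: 14 methyl (5E)-3-hydroxy-6-methyl-2-methylidenenona-5,8-dienoate, via vinylalane 13 (not isolated)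
Conditions: DIBAL-H, NMO, THF, 0 °C; then 11, 0 °C to rt
Reagents that add atoms: none
Why: Vinylalumination (hydroalumination of the propiolate, then 1,2-addition of the α-ester vinylalane) gives the Morita–Baylis–Hillman-type adduct quickly and without amine base, so the β,γ-alkene does not isomerise; the racemic carbinol centre is erased in step 7.

Step 7
Reactants: 14 methyl (5E)-3-hydroxy-6-methyl-2-methylidenenona-5,8-dienoate
Product: 15 methyl (2Z,5E)-2-(bromomethyl)-6-methylnona-2,5,8-trienoate
Conditions: NBS, Me2S, CH2Cl2, 0 °C to rt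
Reagents that add atoms: N-bromosuccinimide O=C1CCC(=O)N1Br
Why: Corey–Kim-type activation of the allylic alcohol followed by SN2′ bromide attack gives the rearranged, thermodynamically preferred (2Z)-allylic bromide, as is standard for Baylis–Hillman adducts.

Step 8
Reactants: 5 (3S,7R)-7-hydroxy-3,7-dimethylnon-8-enal; 15 methyl (2Z,5E)-2-(bromomethyl)-6-methylnona-2,5,8-trienoate
Product: 18 (4R,5S)-5-{(1R,2S,6R)-6-hydroxy-2,6-dimethyl-1-[(phenylamino)oxy]oct-7-en-1-yl}-3-methylidene-4-[(2E)-3-methylhexa-2,5-dien-1-yl]oxolan-2-one, via aminoxy aldehyde 16 (not isolated), via hydroxy ester 17 (not isolated)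
Conditions: L-proline (20 mol%), PhNO (1.0 equiv), DMSO, rt; then 15, In powder, NaI (cat.), DMSO–H2O, rt; then TsOH (cat.), CH2Cl2, rt
Reagents that add atoms: nitrosobenzene O=Nc1ccccc1
Why: One-pot proline α-aminoxylation (enamine O-nitroso aldol, L-proline sets C3 as R) then indium Barbier 2-(methoxycarbonyl)allylation and lactonisation, in which Felkin–Anh/Cornforth attack anti to the aminoxy group sets C2 (S) and the cyclic allylindium transition state of the (Z)-bromide gives the 1,2-syn adduct and hence the cis-lactone (C1 R).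

Step 9
Reactants: 18 (4R,5S)-5-{(1R,2S,6R)-6-hydroxy-2,6-dimethyl-1-[(phenylamino)oxy]oct-7-en-1-yl}-3-methylidene-4-[(2E)-3-methylhexa-2,5-dien-1-yl]oxolan-2-one
Product: 21 (3aR,5R,7R,7aS)-5-[(2S)-2-hydroxypent-4-en-2-yl]-7-[(2S,6R)-6-hydroxy-6-methyloct-7-en-2-yl]-3-methylidenehexahydro-2H-furo[2,3-c]pyran-2-one, via hydroxy lactone 19 (not isolated), via epoxy alcohol 20 (not isolated)
Conditions: ent-Shi ketone (0.3 equiv; the enantiomer of the D-fructose-derived ketone, which gives R,R-epoxides from E-trisubstituted alkenes), Oxone (4 equiv), K2CO3, Bu4NHSO4 (cat.), MeCN–DMM/aq. borate buffer pH 10.5, 0 °C; then CSA (cat.), CH2Cl2, 0 °C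
Reagents that add atoms: potassium peroxymonosulfate (Oxone) [K+].[O-]S(=O)(=O)OO
Why: Proposed new method: an oxidatively triggered aminoxy unmasking–epoxidation–cycloetherification cascade in which the dioxirane/HSO5− N-hydroxylates the N-aryl alkoxyamine, the N-alkoxy-N-hydroxyaniline collapses to the free C3 alcohol 19 and nitrosobenzene (oxidised on to nitrobenzene), the same chiral dioxirane epoxidises the only electron-rich alkene (E-C12=C13) through the spiro transition state to the 12S,13S-epoxide 20, and acid then drives 6-exo-tet attack of O3 at the less substituted C13 with inversion (13R) while C12 keeps its configuration (S) as the tertiary alcohol; the closest known reaction types are the Shi epoxidation/hydroxy-epoxide cyclisation of polyether synthesis, dioxirane N-oxidation of amines and the Cu(II)-mediated N–O cleavage of α-aminoxylation products.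

Step 10
Reactants: 21 (3aR,5R,7R,7aS)-5-[(2S)-2-hydroxypent-4-en-2-yl]-7-[(2S,6R)-6-hydroxy-6-methyloct-7-en-2-yl]-3-methylidenehexahydro-2H-furo[2,3-c]pyran-2-one
Product: 22 CNP0146755.1, (1R,2S,3R,4S,8R,9Z,12S,13R)-8,12-dihydroxy-3,13-epoxycembra-9,15(17)-dien-16,2-olide
Conditions: Grubbs Z-selective cyclometalated Ru nitrato catalyst (10 mol%), (CH2Cl)2, 3 mM, 60 °C, static vacuum
Reagents that add atoms: none
Why: Z-selective ring-closing metathesis in which the catalyst initiates at the unhindered allyl group and the side-bound ruthenacycle forces the syn (Z) C9=C10 alkene on closing onto the vinyl carbinol of the cis-2,6-pre-organised tetrahydropyran, with loss of ethene; the electron-poor α-methylene lactone is inert.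

## Compound list

1 | (R)-(−)-linalool, (3R)-3,7-dimethylocta-1,6-dien-3-ol | CC(C)=CCC[C@@](C)(O)C=C | starting material
2 | (2E,6R)-6-hydroxy-2,6-dimethylocta-2,7-dienal | O=C/C(C)=C/CC[C@@](C)(O)C=C | intermediate
3 | (3R,6E)-9-methoxy-3,7-dimethylnona-1,6,8-trien-3-ol (dienol methyl ether, enol ether geometry mixed) | COC=C/C(C)=C/CC[C@@](C)(O)C=C | intermediate
4 | (2E,7R)-7-hydroxy-3,7-dimethylnona-2,8-dienal (E shown, obtained as E/Z mixture) | O=C/C=C(C)/CCC[C@@](C)(O)C=C | intermediate
5 | (3S,7R)-7-hydroxy-3,7-dimethylnon-8-enal | O=CC[C@@H](C)CCC[C@@](C)(O)C=C | intermediate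
6 | pent-1-en-4-yne | C#CCC=C | starting material
7 | oxirane | C1CO1 | starting material
8 | dimethyl[(1E)-2-methylpenta-1,4-dien-1-yl]alumane (alkenylalane) | C=CC/C(C)=C/[Al](C)C | intermediate
9 | lithium butyl(dimethyl)[(1E)-2-methylpenta-1,4-dien-1-yl]aluminate (lithium alanate) | [Li+].CCCC[Al-](C)(C)/C=C(C)/CC=C | intermediate
10 | (3E)-4-methylhepta-3,6-dien-1-ol | OCC/C=C(C)/CC=C | intermediate
11 | (3E)-4-methylhepta-3,6-dienal | O=CC/C=C(C)/CC=C | intermediate
12 | methyl propiolate | C#CC(=O)OC | starting material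
13 | [1-(methoxycarbonyl)ethenyl]bis(2-methylpropyl)alumane (vinylalane) | C=C(C(=O)OC)[Al](CC(C)C)CC(C)C | intermediate
14 | methyl (5E)-3-hydroxy-6-methyl-2-methylidenenona-5,8-dienoate (racemic) | COC(=O)C(=C)C(O)C/C=C(C)/CC=C | intermediate
15 | methyl (2Z,5E)-2-(bromomethyl)-6-methylnona-2,5,8-trienoate | COC(=O)/C(CBr)=C/C/C=C(C)/CC=C | intermediate
16 | (2R,3S,7R)-7-hydroxy-3,7-dimethyl-2-[(phenylamino)oxy]non-8-enal (aminoxy aldehyde) | O=C[C@H](ONc1ccccc1)[C@@H](C)CCC[C@@](C)(O)C=C | intermediate
17 | methyl (3R,4S,5R,6S,10R)-4,10-dihydroxy-6,10-dimethyl-2-methylidene-3-[(2E)-3-methylhexa-2,5-dien-1-yl]-5-[(phenylamino)oxy]dodec-11-enoate (hydroxy ester) | COC(=O)C(=C)[C@@H](C/C=C(C)/CC=C)[C@H](O)[C@H](ONc1ccccc1)[C@@H](C)CCC[C@@](C)(O)C=C | intermediate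
18 | (4R,5S)-5-{(1R,2S,6R)-6-hydroxy-2,6-dimethyl-1-[(phenylamino)oxy]oct-7-en-1-yl}-3-methylidene-4-[(2E)-3-methylhexa-2,5-dien-1-yl]oxolan-2-one | C=C1C(=O)O[C@H]([C@H](ONc2ccccc2)[C@@H](C)CCC[C@@](C)(O)C=C)[C@@H]1C/C=C(C)/CC=C | intermediate
19 | (4R,5S)-5-[(1R,2S,6R)-1,6-dihydroxy-2,6-dimethyloct-7-en-1-yl]-3-methylidene-4-[(2E)-3-methylhexa-2,5-dien-1-yl]oxolan-2-one (hydroxy lactone) | C=C1C(=O)O[C@H]([C@H](O)[C@@H](C)CCC[C@@](C)(O)C=C)[C@@H]1C/C=C(C)/CC=C | intermediate
20 | (4R,5S)-5-[(1R,2S,6R)-1,6-dihydroxy-2,6-dimethyloct-7-en-1-yl]-3-methylidene-4-{[(2S,3S)-3-methyl-3-(prop-2-en-1-yl)oxiran-2-yl]methyl}oxolan-2-one (epoxy alcohol) | C=C1C(=O)O[C@H]([C@H](O)[C@@H](C)CCC[C@@](C)(O)C=C)[C@@H]1C[C@@H]2O[C@@]2(C)CC=C | intermediate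
21 | (3aR,5R,7R,7aS)-5-[(2S)-2-hydroxypent-4-en-2-yl]-7-[(2S,6R)-6-hydroxy-6-methyloct-7-en-2-yl]-3-methylidenehexahydro-2H-furo[2,3-c]pyran-2-one | C=C1C(=O)O[C@@H]2[C@@H]([C@@H](C)CCC[C@@](C)(O)C=C)O[C@H](C[C@H]12)[C@@](C)(O)CC=C | intermediate
22 | CNP0146755.1, (1R,2S,3R,4S,8R,9Z,12S,13R)-8,12-dihydroxy-3,13-epoxycembra-9,15(17)-dien-16,2-olide | C=C1C(=O)O[C@@H]2[C@@H]3O[C@H](C[C@H]12)[C@@](C)(O)C/C=C\[C@](C)(O)CCC[C@@H]3C | target

## Step count and risks

Total steps: 10. Longest linear sequence: 7 (steps 4, 5, 6, 7, 8, 9, 10). The linalool branch is steps 1–3 and joins at step 8.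

The three steps most likely to fail:

Step 8. The α-aminoxy aldehyde 16 is labile, and the N–H/O pair could chelate indium and erode the Felkin (2,3-anti) selectivity. The fallback sets out from 5 (with 15). MacMillan–Sibi α-oxyamination of 5 (imidazolidinone catalyst, TEMPO, FeCl3/NaNO2/O2) gives the isolable (2R,3S,7R)-7-hydroxy-3,7-dimethyl-2-[(2,2,6,6-tetramethylpiperidin-1-yl)oxy]non-8-enal F1. Nozaki–Hiyama allylation of this aldehyde with 15 (CrCl2, THF; non-chelating, Felkin- and cis-lactone-selective) and acid lactonisation give (4R,5S)-5-{(1R,2S,6R)-6-hydroxy-2,6-dimethyl-1-[(2,2,6,6-tetramethylpiperidin-1-yl)oxy]oct-7-en-1-yl}-3-methylidene-4-[(2E)-3-methylhexa-2,5-dien-1-yl]oxolan-2-one F2. Zn/AcOH then cleaves the N–O bond and the sequence comes back to the route at 19, which is isolated and taken through the epoxidation and cyclisation of step 9.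

Step 9 (the proposed new step). N-oxidation could stop at a nitroxide, liberated nitrosobenzene could undergo an ene reaction with C12=C13, or 7-endo opening could compete. The fallback uses known chemistry and sets out from 18. Zn, AcOH/THF cleaves the N–O bond reductively to hydroxy lactone 19, which is isolated. Ordinary Shi epoxidation with the ent-ketone gives epoxy alcohol 20, which is isolated. CSA in CH2Cl2 then effects the 6-exo cyclisation, coming back to the route at 21. This fallback makes no compound outside the compound list (none F0).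

Step 10. The vinyl group sits on a quaternary carbinol, and a 12-membered oxacycle has no built-in preference for Z. The fallback sets out from 21. iPr2Si(OTf)2 with 2,6-lutidine ties the two tertiary hydroxyls together as the 8,12-O-[di(propan-2-yl)silylene] bis-ether of 21 F3. Grubbs II RCM then closes an eight-membered dioxasilacycle in which only the Z alkene can form, giving the 8,12-O-[di(propan-2-yl)silylene] bis-ether of 22 F4. HF·pyridine removes the tether and the sequence comes back to the route at 22.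

Further compounds

F1 | step 8 | (2R,3S,7R)-7-hydroxy-3,7-dimethyl-2-[(2,2,6,6-tetramethylpiperidin-1-yl)oxy]non-8-enal | O=C[C@H](ON1C(C)(C)CCCC1(C)C)[C@@H](C)CCC[C@@](C)(O)C=C
F2 | step 8 | (4R,5S)-5-{(1R,2S,6R)-6-hydroxy-2,6-dimethyl-1-[(2,2,6,6-tetramethylpiperidin-1-yl)oxy]oct-7-en-1-yl}-3-methylidene-4-[(2E)-3-methylhexa-2,5-dien-1-yl]oxolan-2-one | C=C1C(=O)O[C@H]([C@H](ON2C(C)(C)CCCC2(C)C)[C@@H](C)CCC[C@@](C)(O)C=C)[C@@H]1C/C=C(C)/CC=C
F0 | step 9 | none | none
F3 | step 10 | 8,12-O-[di(propan-2-yl)silylene] bis-ether of 21 | C=C1C(=O)O[C@@H]2[C@@H]([C@@H](C)CCC[C@@](C)(O3)C=C)O[C@H](C[C@H]12)[C@@](C)(O[Si]3(C(C)C)C(C)C)CC=C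
F4 | step 10 | 8,12-O-[di(propan-2-yl)silylene] bis-ether of 22 (9Z) | C=C1C(=O)O[C@@H]2[C@@H]3O[C@H](C[C@H]12)[C@@](C)(O[Si]4(C(C)C)C(C)C)C/C=C\[C@](C)(O4)CCC[C@@H]3C
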